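**Retrosynthetic overview**
1. Target ⇐ selective acylation and ether cleavage of a cyclohexene cis-1,6-diol carrying a 2-naphthylmethyl (NAP) ether at C2–O and 4-methoxybenzyl (PMB) ethers at C5–O and C7–O.
2. Key disconnection C1–C6: SmI2 pinacol cyclisation of a (Z)-1,6-keto-aldehyde; a ketyl (carbonyl carbon with inverted polarity) joins two carbonyl carbons and sets both new carbinol centres.
3. Keto-aldehyde ⇐ ω-hydroxy ketone ⇐ seven-membered unsaturated lactone + (alkoxymethyl)lithium, which brings C7.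
4. Lactone ⇐ ring-closing metathesis (locks the Z olefin) of an ester built from two 2-alkoxybut-3-enyl units of opposite configuration, both made from butadiene monoepoxide by Pd-catalysed asymmetric alcohol addition.
5. Ring order: the temporary seven-membered lactone first, then opened again; the cyclohexene, the only ring of the target, second.

Assumption: ring positions in all cyclohexene compounds are numbered as in the target name (C1 quaternary carbinol, C2 CH–OH, C3=C4, C5 CH–OBz, C6 CH–OAc, C7 the CH2O carbon), and in steps 1 and 2 the Trost ligand antipode is the one that gives the stated configuration (opposite antipodes for the two steps).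

**Step 1**
Reactants: 1 butadiene monoepoxide (racemic 2-vinyloxirane); 2 4-methoxybenzyl alcohol
Product: 3 (R)-2-[(4-methoxybenzyl)oxy]but-3-en-1-ol
Conditions: Pd2(dba)3·CHCl3 (1 mol%), DACH-phenyl Trost ligand (3 mol%, antipode giving 2R), Et3B (1 mol%), CH2Cl2, rt
Reagents that add atoms: none
Why: Trost dynamic kinetic asymmetric allylic etherification, in which zerovalent palladium opens the racemic vinyl epoxide to interconverting π-allyl complexes and the boron co-catalyst delivers the alcohol to the internal allyl carbon under ligand control, setting the R centre (later C5).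

**Step 2**
Reactants: 1 butadiene monoepoxide; 4 naphthalen-2-ylmethanol
Product: 5 (S)-2-(naphthalen-2-ylmethoxy)but-3-en-1-ol
Conditions: Pd2(dba)3·CHCl3 (1 mol%), DACH-phenyl Trost ligand (3 mol%, antipode giving 2S), Et3B (1 mol%), CH2Cl2, rt
Reagents that add atoms: none
Why: The same Trost dynamic kinetic asymmetric etherification with the other ligand antipode and a primary benzylic-type alcohol sets the S centre (later C2).

**Step 3**
Reactants: 5 (S)-2-(naphthalen-2-ylmethoxy)but-3-en-1-ol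
Product: 7 (S)-2-(naphthalen-2-ylmethoxy)but-3-enoic acid, via aldehyde 6 (not isolated)
Conditions: TEMPO (0.2 equiv), PhI(OAc)2 (2.2 equiv), MeCN/H2O (1:1), 0 °C to rt
Reagents that add atoms: water O
Why: TEMPO/PhI(OAc)2 oxoammonium oxidation takes the primary alcohol through the aldehyde hydrate to the acid under mildly acidic conditions, so the allylic α-centre is not epimerised, the vinyl group is not moved into conjugation, and the NAP ether is untouched.

**Step 4**
Reactants: 3 (R)-2-[(4-methoxybenzyl)oxy]but-3-en-1-ol; 7 (S)-2-(naphthalen-2-ylmethoxy)but-3-enoic acid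
Product: 8 (R)-2-[(4-methoxybenzyl)oxy]but-3-en-1-yl (S)-2-(naphthalen-2-ylmethoxy)but-3-enoate
Conditions: PPh3, DIAD, THF, 0 °C to rt
Reagents that add atoms: none
Why: Mitsunobu esterification activates the primary alcohol (SN2 at CH2, no stereocentre involved) and uses the acid only as its carboxylate, so the epimerisable acid is never turned into an activated acyl species.

**Step 5**
Reactants: 8 (R)-2-[(4-methoxybenzyl)oxy]but-3-en-1-yl (S)-2-(naphthalen-2-ylmethoxy)but-3-enoate
Product: 9 (3S,6R)-6-[(4-methoxybenzyl)oxy]-3-(naphthalen-2-ylmethoxy)-6,7-dihydrooxepin-2(3H)-one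
Conditions: second-generation Grubbs catalyst (5 mol%), Ti(OiPr)4 (0.3 equiv), 1,4-benzoquinone (10 mol%), CH2Cl2 (2 mM), reflux
Reagents that add atoms: none
Why: Ring-closing metathesis of the two vinyl groups gives the seven-membered lactone, whose ring forces the Z olefin; high dilution and Ti(OiPr)4 counter oligomerisation and carbonyl chelation of the ruthenium carbene, and benzoquinone suppresses olefin migration.

**Step 6**
Reactants: 10 tributyl(iodomethyl)stannane; 2 4-methoxybenzyl alcohol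
Product: 11 tributyl{[(4-methoxybenzyl)oxy]methyl}stannane
Conditions: NaH, THF/DMF, 0 °C to rt
Reagents that add atoms: none
Why: Williamson ether synthesis, SN2 displacement of iodide at the unhindered stannylmethyl carbon by the sodium alkoxide.

**Step 7**
Reactants: 9 (3S,6R)-6-[(4-methoxybenzyl)oxy]-3-(naphthalen-2-ylmethoxy)-6,7-dihydrooxepin-2(3H)-one; 11 tributyl{[(4-methoxybenzyl)oxy]methyl}stannane
Product: 13 (3S,6R,Z)-7-hydroxy-1,6-bis[(4-methoxybenzyl)oxy]-3-(naphthalen-2-ylmethoxy)hept-4-en-2-one, via alkoxymethyllithium 12 (not isolated)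
Conditions: 11 (1.5 equiv), n-BuLi, THF, −78 °C, 10 min; then 9, −78 °C; AcOH quench at −78 °C
Reagents that add atoms: none
Why: Tin–lithium exchange gives the α-alkoxymethyllithium, which adds once to the lactone carbonyl at −78 °C (as in ketose syntheses from aldonolactones), and the cold quench releases the ketone and the primary alcohol without touching the α-centre.

**Step 8**
Reactants: 13 (3S,6R,Z)-7-hydroxy-1,6-bis[(4-methoxybenzyl)oxy]-3-(naphthalen-2-ylmethoxy)hept-4-en-2-one
Product: 15 (1S,2S,5R,6S)-5-[(4-methoxybenzyl)oxy]-1-{[(4-methoxybenzyl)oxy]methyl}-2-(naphthalen-2-ylmethoxy)cyclohex-3-ene-1,6-diol, via keto-aldehyde 14 (not isolated)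
Conditions: (COCl)2, DMSO, THF, −78 °C, then iPr2NEt, to −40 °C; cannulate into SmI2 (5 equiv), t-BuOH (3 equiv), THF, −78 °C to −20 °C
Reagents that add atoms: none
Why: One-pot Swern oxidation and SmI2 pinacol cyclisation, in which single-electron transfer makes the aldehyde carbon a nucleophilic ketyl that attacks the ketone carbon; trivalent samarium bridging both oxygens gives the cis-diol, and each new C–O bond sits anti to the neighbouring ether oxygen (the known outcome for α,α'-dialkoxy 1,6-dicarbonyls), which sets C1 and C6.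

**Step 9**
Reactants: 15 (1S,2S,5R,6S)-5-[(4-methoxybenzyl)oxy]-1-{[(4-methoxybenzyl)oxy]methyl}-2-(naphthalen-2-ylmethoxy)cyclohex-3-ene-1,6-diol
Product: 16 (1R,2S,5R,6S)-6-acetoxy-5-[(4-methoxybenzyl)oxy]-1-{[(4-methoxybenzyl)oxy]methyl}-2-(naphthalen-2-ylmethoxy)cyclohex-3-en-1-ol
Conditions: Ac2O, pyridine, DMAP (cat.), CH2Cl2, 0 °C
Reagents that add atoms: acetic anhydride CC(=O)OC(C)=O
Why: Nucleophile-catalysed acylation takes the secondary C6 hydroxyl only, because the tertiary C1 hydroxyl is too hindered.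

**Step 10**
Reactants: 16 (1R,2S,5R,6S)-6-acetoxy-5-[(4-methoxybenzyl)oxy]-1-{[(4-methoxybenzyl)oxy]methyl}-2-(naphthalen-2-ylmethoxy)cyclohex-3-en-1-ol
Product: 17 (1R,2S,5R,6S)-6-acetoxy-1-(hydroxymethyl)-2-(naphthalen-2-ylmethoxy)cyclohex-3-ene-1,5-diol
Conditions: (NH4)2Ce(NO3)6 (4.5 equiv), MeCN/H2O (9:1), 0 °C
Reagents that add atoms: none
Why: Oxidative ether cleavage by single-electron transfer, in which tetravalent cerium removes both electron-rich PMB ethers while the less easily oxidised NAP ether, the acetate and the alkene survive (known PMB/NAP orthogonality).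

**Step 11**
Reactants: 17 (1R,2S,5R,6S)-6-acetoxy-1-(hydroxymethyl)-2-(naphthalen-2-ylmethoxy)cyclohex-3-ene-1,5-diol
Product: 18 [(1R,2S,5R,6S)-6-acetoxy-5-(benzoyloxy)-1-hydroxy-2-(naphthalen-2-ylmethoxy)cyclohex-3-en-1-yl]methyl benzoate
Conditions: BzCl (2.5 equiv), pyridine, DMAP (cat.), CH2Cl2, 0 °C to rt
Reagents that add atoms: benzoyl chloride O=C(Cl)c1ccccc1
Why: Acylation of the primary C7 and the secondary allylic C5 hydroxyls, with the tertiary hydroxyl again inert.

**Step 12**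
Reactants: 18 [(1R,2S,5R,6S)-6-acetoxy-5-(benzoyloxy)-1-hydroxy-2-(naphthalen-2-ylmethoxy)cyclohex-3-en-1-yl]methyl benzoate
Product: 19 [(1R,2S,5R,6S)-6-acetoxy-5-(benzoyloxy)-1,2-dihydroxycyclohex-3-en-1-yl]methyl benzoate (target)
Conditions: DDQ (2 equiv), CH2Cl2/H2O (10:1), rt
Reagents that add atoms: none
Why: DDQ oxidative cleavage of the NAP ether (hydride abstraction, hydrolysis of the oxocarbenium ion) frees the C2 hydroxyl; the esters, the alkene and the electron-poor allylic alcohol are inert and no stereocentre is touched.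

**Compound list**
1 | butadiene monoepoxide (racemic 2-vinyloxirane) | C=CC1CO1 | starting material
2 | 4-methoxybenzyl alcohol | COc1ccc(CO)cc1 | starting material
3 | (R)-2-[(4-methoxybenzyl)oxy]but-3-en-1-ol | OC[C@H](OCc1ccc(OC)cc1)C=C | intermediate
4 | naphthalen-2-ylmethanol | OCc1ccc2ccccc2c1 | starting material
5 | (S)-2-(naphthalen-2-ylmethoxy)but-3-en-1-ol | OC[C@@H](OCc1ccc2ccccc2c1)C=C | intermediate
6 | (S)-2-(naphthalen-2-ylmethoxy)but-3-enal | O=C[C@@H](OCc1ccc2ccccc2c1)C=C | intermediate (not isolated)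
7 | (S)-2-(naphthalen-2-ylmethoxy)but-3-enoic acid | OC(=O)[C@@H](OCc1ccc2ccccc2c1)C=C | intermediate
8 | (R)-2-[(4-methoxybenzyl)oxy]but-3-en-1-yl (S)-2-(naphthalen-2-ylmethoxy)but-3-enoate | C=C[C@H](OCc1ccc2ccccc2c1)C(=O)OC[C@H](OCc1ccc(OC)cc1)C=C | intermediate
9 | (3S,6R)-6-[(4-methoxybenzyl)oxy]-3-(naphthalen-2-ylmethoxy)-6,7-dihydrooxepin-2(3H)-one | O=C1OC[C@H](OCc2ccc(OC)cc2)C=C[C@@H]1OCc1ccc2ccccc2c1 | intermediate
10 | tributyl(iodomethyl)stannane | CCCC[Sn](CCCC)(CCCC)CI | starting material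
11 | tributyl{[(4-methoxybenzyl)oxy]methyl}stannane | CCCC[Sn](CCCC)(CCCC)COCc1ccc(OC)cc1 | intermediate
12 | {[(4-methoxybenzyl)oxy]methyl}lithium | [Li]COCc1ccc(OC)cc1 | intermediate (not isolated)
13 | (3S,6R,Z)-7-hydroxy-1,6-bis[(4-methoxybenzyl)oxy]-3-(naphthalen-2-ylmethoxy)hept-4-en-2-one | OC[C@H](OCc1ccc(OC)cc1)/C=C\[C@H](OCc1ccc2ccccc2c1)C(=O)COCc1ccc(OC)cc1 | intermediate
14 | (2R,5S,Z)-2,7-bis[(4-methoxybenzyl)oxy]-5-(naphthalen-2-ylmethoxy)-6-oxohept-3-enal | O=C[C@H](OCc1ccc(OC)cc1)/C=C\[C@H](OCc1ccc2ccccc2c1)C(=O)COCc1ccc(OC)cc1 | intermediate (not isolated)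
15 | (1S,2S,5R,6S)-5-[(4-methoxybenzyl)oxy]-1-{[(4-methoxybenzyl)oxy]methyl}-2-(naphthalen-2-ylmethoxy)cyclohex-3-ene-1,6-diol | O[C@H]1[C@H](OCc2ccc(OC)cc2)C=C[C@H](OCc2ccc3ccccc3c2)[C@]1(O)COCc1ccc(OC)cc1 | intermediate
16 | (1R,2S,5R,6S)-6-acetoxy-5-[(4-methoxybenzyl)oxy]-1-{[(4-methoxybenzyl)oxy]methyl}-2-(naphthalen-2-ylmethoxy)cyclohex-3-en-1-ol | CC(=O)O[C@H]1[C@H](OCc2ccc(OC)cc2)C=C[C@H](OCc2ccc3ccccc3c2)[C@]1(O)COCc1ccc(OC)cc1 | intermediate
17 | (1R,2S,5R,6S)-6-acetoxy-1-(hydroxymethyl)-2-(naphthalen-2-ylmethoxy)cyclohex-3-ene-1,5-diol | CC(=O)O[C@H]1[C@H](O)C=C[C@H](OCc2ccc3ccccc3c2)[C@]1(O)CO | intermediate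
18 | [(1R,2S,5R,6S)-6-acetoxy-5-(benzoyloxy)-1-hydroxy-2-(naphthalen-2-ylmethoxy)cyclohex-3-en-1-yl]methyl benzoate | CC(=O)O[C@H]1[C@H](OC(=O)c2ccccc2)C=C[C@H](OCc2ccc3ccccc3c2)[C@]1(O)COC(=O)c1ccccc1 | intermediate
19 | [(1R,2S,5R,6S)-6-acetoxy-5-(benzoyloxy)-1,2-dihydroxycyclohex-3-en-1-yl]methyl benzoate | CC(=O)O[C@H]1[C@H](OC(=O)c2ccccc2)C=C[C@H](O)[C@]1(O)COC(=O)c1ccccc1 | target

**Step count**
Total: 12 steps. Longest linear sequence: 10 steps (steps 2, 3, 4, 5, 7, 8, 9, 10, 11, 12).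

**Three steps most likely to fail**

Step 8 (pinacol cyclisation). The risks are simple carbonyl reduction, loss of an α-alkoxy group from a ketyl, or the wrong facial sense at the ketone.

Step 7 (lactone opening). The risks are enolisation of the β,γ-unsaturated lactone by the basic organolithium and double addition. The fallback sets out from lactone 9 and comes back at hydroxy ketone 13. Aminolysis with MeNH(OMe)·HCl and Me2AlCl (CH2Cl2, 0 °C) opens 9 to the Weinreb amide (2S,5R,Z)-6-hydroxy-N-methoxy-5-[(4-methoxybenzyl)oxy]-N-methyl-2-(naphthalen-2-ylmethoxy)hex-3-enamide F1. Reagent 12 (2.5 equiv, −78 °C; the first equivalent deprotonates the hydroxyl) then adds once through the stable N-methoxy chelate and gives 13 on quench.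

Step 5 (ring-closing metathesis). The seven-membered lactone must close against the s-trans preference of the ester, and oligomers may form instead. The fallback sets out from alcohol 5 and comes back at lactone 9, replacing the ester tether by a flexible acetal tether. Alcohol 5 is oxidised with Dess–Martin periodinane to aldehyde 6 (isolated here), which is condensed with 3 (2.2 equiv, PPTS, 4 Å sieves, CH2Cl2) to the acetal (S)-3-(naphthalen-2-ylmethoxy)-4,4-bis{[(R)-2-[(4-methoxybenzyl)oxy]but-3-en-1-yl]oxy}but-1-ene F2. Ring-closing metathesis (second-generation Grubbs catalyst, CH2Cl2, reflux) gives the cyclic acetal (3S,6R)-6-[(4-methoxybenzyl)oxy]-2-{[(R)-2-[(4-methoxybenzyl)oxy]but-3-en-1-yl]oxy}-3-(naphthalen-2-ylmethoxy)-2,3,6,7-tetrahydrooxepine F3 as both anomers. Mild hydrolysis (PPTS, acetone/H2O) gives the lactol (3S,6R)-6-[(4-methoxybenzyl)oxy]-3-(naphthalen-2-ylmethoxy)-2,3,6,7-tetrahydrooxepin-2-ol F4 and returns one equivalent of 3. Ag2CO3 on Celite (toluene, reflux) oxidises the lactol to 9.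

**Further compounds**
F1 | step 7 | (2S,5R,Z)-6-hydroxy-N-methoxy-5-[(4-methoxybenzyl)oxy]-N-methyl-2-(naphthalen-2-ylmethoxy)hex-3-enamide | CON(C)C(=O)[C@@H](OCc1ccc2ccccc2c1)/C=C\[C@@H](OCc1ccc(OC)cc1)CO
F2 | step 5 | (S)-3-(naphthalen-2-ylmethoxy)-4,4-bis{[(R)-2-[(4-methoxybenzyl)oxy]but-3-en-1-yl]oxy}but-1-ene | C=C[C@H](OCc1ccc2ccccc2c1)C(OC[C@H](OCc1ccc(OC)cc1)C=C)OC[C@H](OCc1ccc(OC)cc1)C=C
F3 | step 5 | (3S,6R)-6-[(4-methoxybenzyl)oxy]-2-{[(R)-2-[(4-methoxybenzyl)oxy]but-3-en-1-yl]oxy}-3-(naphthalen-2-ylmethoxy)-2,3,6,7-tetrahydrooxepine (both anomers) | C=C[C@@H](OCc1ccc(OC)cc1)COC1OC[C@H](OCc2ccc(OC)cc2)C=C[C@@H]1OCc1ccc2ccccc2c1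
F4 | step 5 | (3S,6R)-6-[(4-methoxybenzyl)oxy]-3-(naphthalen-2-ylmethoxy)-2,3,6,7-tetrahydrooxepin-2-ol (both anomers) | OC1OC[C@H](OCc2ccc(OC)cc2)C=C[C@@H]1OCc1ccc2ccccc2c1
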